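**Retrosynthetic overview** (target numbering: C1 bridgehead next to C8 and C2; C2 C=O; C3 aroyl carbon; C4 enol C–OH; C5 bridgehead; C6 CH2; C7 CH; C8 CMe2; C9 bridging C=O)
1. Ring B (C1–C9–C5–C6–C7–C8) is cut at C5–C6 and at the quaternary–quaternary bond C1–C8. This gives a flat, achiral 3-aroyl-1,5-diprenylphloroglucinol (ring A still aromatic) and the C6–C7–C8 bis-electrophile 2-(acetoxymethyl)-3-methylbut-2-enal.
2. Enabling feature: in ring A, C1 and C5 are two equivalent enolate carbons of the vinylogous acid C2–C3(aroyl)–C4, held 1,3 to each other across C9, while C3 is blocked by the aroyl group. A three-atom electrophile can therefore bridge C1 and C5, and only on one face.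
3. The formyl group on C7 is a temporary activating group (it makes C8 a Michael acceptor). It later becomes the CH2 of the C7 prenyl group through two Wittig reactions.
4. C1 and C5 are set by a chiral ammonium ion pair in the first C-alkylation; C7 is set by equilibration of the formyl group to the exo (equatorial) position.
5. Ring order: catechol ring and ring A are bought as arenes and joined by Houben–Hoesch acylation; a temporary dioxole ring protects the catechol (step 2, removed in step 8); ring B is closed last (step 7).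

Key step: step 7

Remark: the sense of induction of the ammonium ion pair in step 7 cannot be assigned in advance; both pseudo-enantiomeric catalysts (cinchonine and cinchonidine series) exist, and the one that gives the (1S,5S) series is used.
Remark: the orthoformate carbon of 5, 6 and 11–14 is a stereocentre without consequence; these compounds are carried as epimer mixtures at that carbon (left open in the SMILES) and the centre is removed in step 8.

**Step 1**
Reactants: 1 phloroglucinol; 2 3,4-dihydroxybenzonitrile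
Product: 4 maclurin (3,4-dihydroxyphenyl)(2,4,6-trihydroxyphenyl)methanone, via ketiminium chloride 3 (not isolated)
Conditions: ZnCl2 (cat.), HCl (g), Et2O, 0 °C; then H2O, 100 °C
Reagents that add atoms: water, O
Why: Houben–Hoesch acylation, in which the HCl/ZnCl2-activated nitrile attacks the most electron-rich arene once (the ketiminium salt deactivates the ring) and hydrolysis should give the benzophenone; no stereocentre is formed.

**Step 2**
Reactants: 4 maclurin
Product: 5 (2-ethoxy-1,3-benzodioxol-5-yl)(2,4,6-trihydroxyphenyl)methanone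
Conditions: HC(OEt)3, Amberlyst-15 (cat.), toluene/1,4-dioxane, 100 °C, EtOH distilled off
Reagents that add atoms: triethyl orthoformate, CCOC(OCC)OCC
Why: Acid-catalysed transorthoesterification, in which only the catechol 1,2-diol can close the five-membered cyclic orthoformate while acyclic aryl orthoformates of the isolated phloroglucinol hydroxyls revert on work-up; the new acetal carbon is an inconsequential stereocentre.

**Step 3**
Reactants: 5 (2-ethoxy-1,3-benzodioxol-5-yl)(2,4,6-trihydroxyphenyl)methanone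
Product: 6 (2-ethoxy-1,3-benzodioxol-5-yl)[2,4,6-trihydroxy-3,5-bis(3-methylbut-2-en-1-yl)phenyl]methanone
Conditions: prenyl bromide (2.2 equiv), 10% aq. KOH, 0 °C
Reagents that add atoms: prenyl bromide, CC(C)=CCBr
Why: C-Alkylation of the acylphloroglucinol polyanion with an allylic bromide in water should occur at the two free ring carbons, the orthoformate being inert to base; over-alkylation is the known limit of this reaction.

**Step 4**
Reactants: 7 diethyl 2-(propan-2-ylidene)propanedioate
Product: 8 2-(propan-2-ylidene)propane-1,3-diol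
Conditions: DIBAL-H (4.5 equiv), CH2Cl2, −78 → 0 °C; aq. Rochelle salt
Reagents that add atoms: none
Why: 1,2-Reduction of both esters of the alkylidene malonate by DIBAL-H should give the allylic diol, the β,β-disubstituted alkene resisting conjugate reduction.

**Step 5**
Reactants: 8 2-(propan-2-ylidene)propane-1,3-diol
Product: 9 2-(hydroxymethyl)-3-methylbut-2-en-1-yl acetate
Conditions: vinyl acetate, immobilised Candida antarctica lipase B (cat.), THF, 23 °C
Reagents that add atoms: vinyl acetate, CC(=O)OC=C
Why: Lipase-catalysed transesterification with an irreversible acyl donor should acylate one of the two equivalent primary hydroxyls and stop at the monoester.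

**Step 6**
Reactants: 9 2-(hydroxymethyl)-3-methylbut-2-en-1-yl acetate
Product: 10 2-formyl-3-methylbut-2-en-1-yl acetate [2-(acetoxymethyl)-3-methylbut-2-enal]
Conditions: PhI(OAc)2 (1.1 equiv), TEMPO (10 mol%), CH2Cl2, 23 °C
Reagents that add atoms: none
Why: Oxoammonium (TEMPO) oxidation of the primary allylic alcohol should give the enal without touching the acetate; the alkene carries two identical methyls, so there is no geometry issue.

**Step 7**
Reactants: 6 (2-ethoxy-1,3-benzodioxol-5-yl)[2,4,6-trihydroxy-3,5-bis(3-methylbut-2-en-1-yl)phenyl]methanone; 10 2-formyl-3-methylbut-2-en-1-yl acetate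
Product: 13 exo-aldehyde (1S,5S,7R)-3-[(2-ethoxy-1,3-benzodioxol-5-yl)carbonyl]-4-hydroxy-8,8-dimethyl-1,5-bis(3-methylbut-2-en-1-yl)-2,9-dioxobicyclo[3.3.1]non-3-ene-7-carbaldehyde, via dearomatised enal 11 (not isolated), via endo-formyl epimer 12 (not isolated)
Conditions: 10 (1.5 equiv), dimeric cinchona phase-transfer catalyst [2,7-bis(O-allylcinchoninium-N-methyl)- or 2,7-bis(O-allylcinchonidinium-N-methyl)naphthalene dibromide, 10 mol%; pseudo-enantiomer chosen for the (1S,5S) series], CsOH·H2O (4 equiv), 4 Å MS, CH2Cl2, −50 °C; then MeOH, −50 → 23 °C; pH 6 phosphate buffer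
Reagents that add atoms: none
Why: The phloroglucinolate of 6, ion-paired with the chiral bis-ammonium cation, is C-alkylated by the allylic acetate terminus of 10 (C5–C6, loss of acetate) to the dearomatised enal 11, whose remaining enolate carbon C1 then adds to the β,β-dimethyl enal terminus C8 in an intramolecular Michael addition that forges the quaternary–quaternary C1–C8 bond. The closest known reaction type is the base-mediated alkylative dearomatisation–annulation of 3,5-diprenylated acylphloroglucinols with α-(acetoxymethyl) enals, including its cinchona phase-transfer-catalysed enantioselective form. Ring B (C1–C9–C5–C6–C7–C8) is closed in the 6-endo-trig mode, the C7=C8 bond of the acceptor lying inside the forming ring. C5 is set by the chiral ion pair, which distinguishes the two enantiotopic faces of the symmetric nucleophile in the first alkylation; C1 follows by geometry, because a three-atom bridge can span C5 and C1 only on the same face; C7 is set by thermodynamics, the kinetically protonated endo-formyl epimer 12 being epimerised through its enolate in methanol to the equatorial (exo) position, where the formyl group avoids the transannular contact with C3 of ring A. The step needs C- over O-alkylation and ring closure at C1 instead of C3: the soft allylic electrophile and the anionic vinylogous acid favour carbon, O-Michael adducts revert, and C3 is the aroyl-bearing carbon flanked by three carbonyls, the least nucleophilic and most hindered position.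

**Step 8**
Reactants: 13 exo-aldehyde
Product: 15 2-[(1S,5S,7S)-3-(3,4-dihydroxybenzoyl)-4-hydroxy-8,8-dimethyl-1,5-bis(3-methylbut-2-en-1-yl)-2,9-dioxobicyclo[3.3.1]non-3-en-7-yl]acetaldehyde, via methyl enol ether 14 (not isolated)
Conditions: MeOCH2PPh3Cl (4 equiv), KHMDS (3.9 equiv), THF, −78 → 0 °C; then 2 M aq. HCl–THF (1:4), 23 °C; aq. NaHCO3 work-up
Reagents that add atoms: (methoxymethyl)triphenylphosphonium chloride, COC[P+](c1ccccc1)(c1ccccc1)c1ccccc1.[Cl-]; water, O
Why: Wittig methoxymethylenation of the formyl group (the triketone is masked in situ as its enolate and the C9 ketone is shielded by two quaternary carbons) followed by acid hydrolysis of the enol ether should give the one-carbon-homologated aldehyde, the same acid cleaving the cyclic orthoformate to the free catechol; C7 is no longer α to a carbonyl after olefination and keeps its configuration (the descriptor changes from R to S only through the priority rules).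

**Step 9**
Reactants: 15 homologated aldehyde
Product: 16 aristophenone A (1S,5S,7R)-3-(3,4-dihydroxybenzoyl)-4-hydroxy-8,8-dimethyl-1,5,7-tris(3-methylbut-2-en-1-yl)bicyclo[3.3.1]non-3-ene-2,9-dione
Conditions: i-PrPPh3I (6 equiv), KHMDS (5.8 equiv), THF–DMPU, −78 → 0 °C; aq. NaH2PO4
Reagents that add atoms: isopropyltriphenylphosphonium iodide, CC(C)[P+](c1ccccc1)(c1ccccc1)c1ccccc1.[I-]
Why: Wittig olefination with the non-stabilised isopropylidene ylide should turn the CH2CHO group into the prenyl group; the three acidic hydroxyls are only deprotonated by the excess ylide and return on work-up, and no stereocentre is touched.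

**Compound list**
1 | phloroglucinol (benzene-1,3,5-triol) | Oc1cc(O)cc(O)c1 | starting material
2 | 3,4-dihydroxybenzonitrile | N#Cc1ccc(O)c(O)c1 | starting material
3 | (3,4-dihydroxyphenyl)(2,4,6-trihydroxyphenyl)methaniminium chloride | [NH2+]=C(c1ccc(O)c(O)c1)c1c(O)cc(O)cc1O.[Cl-] | intermediate
4 | maclurin, (3,4-dihydroxyphenyl)(2,4,6-trihydroxyphenyl)methanone | O=C(c1ccc(O)c(O)c1)c1c(O)cc(O)cc1O | intermediate
5 | (2-ethoxy-1,3-benzodioxol-5-yl)(2,4,6-trihydroxyphenyl)methanone (acetal epimers) | CCOC1Oc2ccc(cc2O1)C(=O)c1c(O)cc(O)cc1O | intermediate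
6 | (2-ethoxy-1,3-benzodioxol-5-yl)[2,4,6-trihydroxy-3,5-bis(3-methylbut-2-en-1-yl)phenyl]methanone (acetal epimers) | CCOC1Oc2ccc(cc2O1)C(=O)c1c(O)c(CC=C(C)C)c(O)c(CC=C(C)C)c1O | intermediate
7 | diethyl 2-(propan-2-ylidene)propanedioate | CCOC(=O)C(=C(C)C)C(=O)OCC | starting material
8 | 2-(propan-2-ylidene)propane-1,3-diol | CC(C)=C(CO)CO | intermediate
9 | 2-(hydroxymethyl)-3-methylbut-2-en-1-yl acetate | CC(C)=C(CO)COC(C)=O | intermediate
10 | 2-formyl-3-methylbut-2-en-1-yl acetate | CC(C)=C(C=O)COC(C)=O | intermediate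
11 | 2-{[(1S)-3-[(2-ethoxy-1,3-benzodioxol-5-yl)carbonyl]-2,4-dihydroxy-1,5-bis(3-methylbut-2-en-1-yl)-6-oxocyclohexa-2,4-dien-1-yl]methyl}-3-methylbut-2-enal (one tautomer drawn; S at the quaternary ring carbon, the later C5) | O=CC(=C(C)C)C[C@]1(CC=C(C)C)C(=O)C(CC=C(C)C)=C(O)C(C(=O)c2ccc3OC(OCC)Oc3c2)=C1O | intermediate
12 | (1S,5S,7S)-3-[(2-ethoxy-1,3-benzodioxol-5-yl)carbonyl]-4-hydroxy-8,8-dimethyl-1,5-bis(3-methylbut-2-en-1-yl)-2,9-dioxobicyclo[3.3.1]non-3-ene-7-carbaldehyde (formyl endo, axial) | O=C[C@H]1C[C@]2(CC=C(C)C)C(=O)[C@@](CC=C(C)C)(C(=O)C(C(=O)c3ccc4OC(OCC)Oc4c3)=C2O)C1(C)C | intermediate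
13 | (1S,5S,7R)-3-[(2-ethoxy-1,3-benzodioxol-5-yl)carbonyl]-4-hydroxy-8,8-dimethyl-1,5-bis(3-methylbut-2-en-1-yl)-2,9-dioxobicyclo[3.3.1]non-3-ene-7-carbaldehyde (formyl exo, equatorial) | O=C[C@@H]1C[C@]2(CC=C(C)C)C(=O)[C@@](CC=C(C)C)(C(=O)C(C(=O)c3ccc4OC(OCC)Oc4c3)=C2O)C1(C)C | intermediate
14 | (1S,5S,7S)-3-[(2-ethoxy-1,3-benzodioxol-5-yl)carbonyl]-4-hydroxy-7-(2-methoxyethenyl)-8,8-dimethyl-1,5-bis(3-methylbut-2-en-1-yl)bicyclo[3.3.1]non-3-ene-2,9-dione (E/Z mixture) | COC=C[C@@H]1C[C@]2(CC=C(C)C)C(=O)[C@@](CC=C(C)C)(C(=O)C(C(=O)c3ccc4OC(OCC)Oc4c3)=C2O)C1(C)C | intermediate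
15 | 2-[(1S,5S,7S)-3-(3,4-dihydroxybenzoyl)-4-hydroxy-8,8-dimethyl-1,5-bis(3-methylbut-2-en-1-yl)-2,9-dioxobicyclo[3.3.1]non-3-en-7-yl]acetaldehyde | O=CC[C@@H]1C[C@]2(CC=C(C)C)C(=O)[C@@](CC=C(C)C)(C(=O)C(C(=O)c3ccc(O)c(O)c3)=C2O)C1(C)C | intermediate
16 | aristophenone A, (1S,5S,7R)-3-(3,4-dihydroxybenzoyl)-4-hydroxy-8,8-dimethyl-1,5,7-tris(3-methylbut-2-en-1-yl)bicyclo[3.3.1]non-3-ene-2,9-dione | CC(C)=CC[C@@H]1C[C@]2(CC=C(C)C)C(=O)[C@@](CC=C(C)C)(C(=O)C(C(=O)c3ccc(O)c(O)c3)=C2O)C1(C)C | target

**Step count and risks**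
Total steps: 9. Longest linear sequence: 6 (steps 1, 2, 3, 7, 8, 9; the enal branch 4, 5, 6, 7, 8, 9 is equally long).

Steps most likely to fail:

1. Step 7. The enantioselectivity may be eroded by uncatalysed background alkylation, or by a competing first bond at C8 (conjugate addition before acetate loss), which leads to the antipodal bicycle. The formyl group may also equilibrate incompletely, because the axial epimer can be held back by reversible aldol capture at C3, and the ring may reopen by retro-Michael reaction. Fallback: starting from 6 and 10, the annulation is run with KHMDS in THF at 65 °C (achiral base, thermodynamic control) to give the racemic exo-aldehyde, that is 13 together with its enantiomer, the (1R,5R,7S)-aldehyde F1. The two are separated by preparative chromatography on a chiral stationary phase, F1 is discarded, and the route is rejoined at 13.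

2. Step 8. The basic ylide may enolise the hindered α-branched aldehyde instead of olefinating it, and the aqueous acid may cyclise a prenyl group onto the enol oxygen. Fallback: starting from 13, addition of vinylcerium dichloride (vinylmagnesium bromide, CeCl3, THF, −78 °C) should give the allylic alcohol F2 as carbinol epimers. Acetylation (Ac2O, pyridine, DMAP, then brief K2CO3/MeOH to return the enol) should give the allylic acetate F3. Pd(0)-catalysed formate reduction (Pd(OAc)2, PBu3, HCO2NH4, THF) should deliver hydride to the internal allyl terminus and give the 7-allyl compound F4. Cross-metathesis with 2-methyl-2-butene (Ru–NHC benzylidene catalyst) should give the orthoformate-protected target F5, and 0.5 M HCl in THF/H2O then cleaves the orthoformate. The route is rejoined at 16, so step 9 is bypassed as well.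

3. Step 9. The trianion may be poorly soluble, and the excess base may enolise or self-condense the CH2CHO group before olefination. Fallback: starting from 15, TBSCl and imidazole in DMF should silylate the two catechol hydroxyls to give the bis-silyl ether F6 (the labile enol silyl ether is lost on work-up). Wittig olefination with isopropylidenetriphenylphosphorane, now with a single acidic hydroxyl, should give the bis-silyl ether of the target F7, and HF·pyridine in THF removes the silyl groups. The route is rejoined at 16.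

**Further compounds**
F1 | step 7 | (1R,5R,7S)-3-[(2-ethoxy-1,3-benzodioxol-5-yl)carbonyl]-4-hydroxy-8,8-dimethyl-1,5-bis(3-methylbut-2-en-1-yl)-2,9-dioxobicyclo[3.3.1]non-3-ene-7-carbaldehyde (enantiomer of 13) | O=C[C@H]1C[C@@]2(CC=C(C)C)C(=O)[C@](CC=C(C)C)(C(=O)C(C(=O)c3ccc4OC(OCC)Oc4c3)=C2O)C1(C)C
F2 | step 8 | (1S,5S,7R)-3-[(2-ethoxy-1,3-benzodioxol-5-yl)carbonyl]-4-hydroxy-7-(1-hydroxyprop-2-en-1-yl)-8,8-dimethyl-1,5-bis(3-methylbut-2-en-1-yl)bicyclo[3.3.1]non-3-ene-2,9-dione (carbinol epimers) | C=CC(O)[C@@H]1C[C@]2(CC=C(C)C)C(=O)[C@@](CC=C(C)C)(C(=O)C(C(=O)c3ccc4OC(OCC)Oc4c3)=C2O)C1(C)C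
F3 | step 8 | 1-[(1S,5S,7R)-3-[(2-ethoxy-1,3-benzodioxol-5-yl)carbonyl]-4-hydroxy-8,8-dimethyl-1,5-bis(3-methylbut-2-en-1-yl)-2,9-dioxobicyclo[3.3.1]non-3-en-7-yl]prop-2-en-1-yl acetate | C=CC(OC(C)=O)[C@@H]1C[C@]2(CC=C(C)C)C(=O)[C@@](CC=C(C)C)(C(=O)C(C(=O)c3ccc4OC(OCC)Oc4c3)=C2O)C1(C)C
F4 | step 8 | (1S,5S,7R)-3-[(2-ethoxy-1,3-benzodioxol-5-yl)carbonyl]-4-hydroxy-8,8-dimethyl-1,5-bis(3-methylbut-2-en-1-yl)-7-(prop-2-en-1-yl)bicyclo[3.3.1]non-3-ene-2,9-dione | C=CC[C@@H]1C[C@]2(CC=C(C)C)C(=O)[C@@](CC=C(C)C)(C(=O)C(C(=O)c3ccc4OC(OCC)Oc4c3)=C2O)C1(C)C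
F5 | step 8 | (1S,5S,7R)-3-[(2-ethoxy-1,3-benzodioxol-5-yl)carbonyl]-4-hydroxy-8,8-dimethyl-1,5,7-tris(3-methylbut-2-en-1-yl)bicyclo[3.3.1]non-3-ene-2,9-dione | CC(C)=CC[C@@H]1C[C@]2(CC=C(C)C)C(=O)[C@@](CC=C(C)C)(C(=O)C(C(=O)c3ccc4OC(OCC)Oc4c3)=C2O)C1(C)C
F6 | step 9 | 2-[(1S,5S,7S)-3-{3,4-bis[(tert-butyldimethylsilyl)oxy]benzoyl}-4-hydroxy-8,8-dimethyl-1,5-bis(3-methylbut-2-en-1-yl)-2,9-dioxobicyclo[3.3.1]non-3-en-7-yl]acetaldehyde | O=CC[C@@H]1C[C@]2(CC=C(C)C)C(=O)[C@@](CC=C(C)C)(C(=O)C(C(=O)c3ccc(O[Si](C)(C)C(C)(C)C)c(O[Si](C)(C)C(C)(C)C)c3)=C2O)C1(C)C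
F7 | step 9 | (1S,5S,7R)-3-{3,4-bis[(tert-butyldimethylsilyl)oxy]benzoyl}-4-hydroxy-8,8-dimethyl-1,5,7-tris(3-methylbut-2-en-1-yl)bicyclo[3.3.1]non-3-ene-2,9-dione | CC(C)=CC[C@@H]1C[C@]2(CC=C(C)C)C(=O)[C@@](CC=C(C)C)(C(=O)C(C(=O)c3ccc(O[Si](C)(C)C(C)(C)C)c(O[Si](C)(C)C(C)(C)C)c3)=C2O)C1(C)C
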